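**Assumption:** the target is taken exactly as drawn in the SMILES, i.e. (2R,3R,5R) in the tetrahydropyran (THP) and (1S,3S,4S) in the cyclohexyl ring. Locants below follow that name (THP C2/C3/C5; cyclohexyl C1′/C3′/C4′). The route is a paper design, not an experimentally tested sequence.

## Retrosynthetic overview

1. Target 17 ⇒ anti Br–Cl addition to the 1-methylcyclohexene of bromo-THP 15 (last step).
2. 15 ⇒ 6-endo bromoetherification of hydroxy-acetate 13 (THP ring formed second).
3. 13 ⇒ non-chelation methyl addition to acetoxy ketone 11 ⇐ Mitsunobu inversion of ketol 9.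
4. 9 ⇒ key Diels–Alder of isoprene with the (S)-α′-hydroxy vinyl ketone 7 (cyclohexene ring formed first; C1′ set by the bought carbinol centre).
5. 7 ⇒ methyl (S)-glycidate, isobutenyl cuprate, Weinreb amide, vinyl Grignard.

## Route

**Step 1**
Reactants: 1, methyl (S)-glycidate; 2, 2-methylprop-1-enylmagnesium bromide
Product: 3, methyl (2S)-2-hydroxy-5-methylhex-4-enoate
Conditions: 2 (1.5 equiv), CuI (10 mol %), THF, −40 → −20 °C
Reagents that add atoms: 2-methylprop-1-enylmagnesium bromide, CC(C)=C[Mg]Br
Why: Cu-catalysed Grignard opening of the glycidate at the unsubstituted C3 (SN2) leaves the bought C2 stereocentre untouched and installs the prenyl chain.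

**Step 2**
Reactants: 3; 4, N,O-dimethylhydroxylamine hydrochloride
Product: 5, (2S)-2-hydroxy-N-methoxy-N,5-dimethylhex-4-enamide
Conditions: 4 (2 equiv), i-PrMgCl (5 equiv), THF, −20 → 0 °C
Reagents that add atoms: N,O-dimethylhydroxylamine hydrochloride, CNOC.Cl
Why: Direct ester-to-Weinreb-amide aminolysis with the magnesium amide tolerates the free α-hydroxyl (as its alkoxide) and does not touch the stereocentre.

**Step 3**
Reactants: 5; 6, vinylmagnesium bromide
Product: 7, (4S)-4-hydroxy-7-methylocta-1,6-dien-3-one
Conditions: 6 (3 equiv), THF, −78 → 0 °C; inverse quench into cold 1 M HCl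
Reagents that add atoms: vinylmagnesium bromide, C=C[Mg]Br
Why: Weinreb ketone synthesis stops at the chelated tetrahedral intermediate, giving the α′-hydroxy vinyl ketone without over-addition; the acidic inverse quench prevents aza-Michael addition of the released amine.

**Step 4 (key step)**
Reactants: 7; 8, isoprene
Product: 9, (2S)-2-hydroxy-5-methyl-1-[(1S)-4-methylcyclohex-3-en-1-yl]hex-4-en-1-one
Conditions: 8 (5 equiv), ZnCl2 (1.1 equiv), CH2Cl2, −40 → −20 °C; chromatography removes the minor C1′ epimer
Reagents that add atoms: isoprene, CC(=C)C=C
Why: Diels–Alder cycloaddition of the Zn-chelated (or H-bonded) s-cis α′-hydroxy enone gives the "para" adduct, with isoprene adding to the face opposite the prenyl-CH2 group of the carbinol centre, which sets C1′ as S; selectivity may be modest because the directing group is only a primary alkyl.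

**Step 5**
Reactants: 9; 10, acetic acid
Product: 11, (2R)-5-methyl-1-[(1S)-4-methylcyclohex-3-en-1-yl]-1-oxohex-4-en-2-yl acetate
Conditions: PPh3, DIAD, AcOH, THF, 0 °C
Reagents that add atoms: acetic acid, CC(=O)O
Why: Mitsunobu SN2 displacement inverts the α-ketol carbon and installs the final acetate; inversion is required because the carbinol configuration that steers the Diels–Alder to the correct C1′ face is opposite to the one in the target.

**Step 6**
Reactants: 11; 12, methyltitanium triisopropoxide
Product: 13, (2R,3R)-2-hydroxy-6-methyl-2-[(1S)-4-methylcyclohex-3-en-1-yl]hept-5-en-3-yl acetate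
Conditions: 12 (3 equiv, from MeLi + ClTi(OiPr)3), Et2O, −30 °C → rt
Reagents that add atoms: methyltitanium triisopropoxide, C[Ti](OC(C)C)(OC(C)C)OC(C)C
Why: The non-chelating, ester-tolerant titanium reagent should add under polar Felkin–Anh control (acetoxy anti to the incoming methyl), giving the 2R tertiary carbinol; chelation control would give the wrong epimer.

**Step 7**
Reactants: 13; 14, 2,4,4,6-tetrabromocyclohexa-2,5-dienone (TBCO)
Product: 15, (2R,3R,5R)-5-bromo-2,6,6-trimethyl-2-[(1S)-4-methylcyclohex-3-en-1-yl]oxan-3-yl acetate
Conditions: TBCO (1.05 equiv), MeNO2, 0 °C → rt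
Reagents that add atoms: TBCO, O=C1C(Br)=CC(Br)(Br)C=C1Br
Why: In this bromoetherification the tertiary OH traps the prenyl bromonium at the more substituted carbon (6-endo) through a chair transition state with the cyclohexenyl group and Br equatorial, giving 5R; the acetate blocks participation by the C3 oxygen, and the ring alkene has no comparably fast internal trap.

**Step 8**
Reactants: 15; 16, tetrabutylammonium dichlorobromate (Bu4N+ BrCl2−)
Product: 17, 8-acetylcaespitol, (2R,3R,5R)-5-bromo-2-[(1S,3S,4S)-3-bromo-4-chloro-4-methylcyclohexyl]-2,6,6-trimethyloxan-3-yl acetate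
Conditions: 16 (1.1 equiv), CH2Cl2, −78 °C; HPLC separation of the two anti adducts
Reagents that add atoms: tetrabutylammonium dichlorobromate, drawn as the Bu4N+ Cl−·BrCl ion pair, CCCC[N+](CCCC)(CCCC)CCCC.[Cl-].ClBr (supplies one Br and one Cl)
Why: Ionic bromochlorination is anti and Markovnikov (Br+ to the secondary carbon, Cl− to the tertiary carbon), which fixes the constitution and the trans Br/Cl relationship. The facial sense relative to C1′ is not enforced: trans-diaxial opening favours the C3′,C4′-bis-epimer, so the all-equatorial target (from the bromonium syn to the C1′ substituent) is expected as the minor adduct.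

## Compound list

1 | methyl (S)-glycidate | COC(=O)[C@@H]1CO1 | starting material
2 | 2-methylprop-1-enylmagnesium bromide | CC(C)=C[Mg]Br | starting material
3 | methyl (2S)-2-hydroxy-5-methylhex-4-enoate | COC(=O)[C@@H](O)CC=C(C)C | intermediate
4 | N,O-dimethylhydroxylamine hydrochloride | CNOC.Cl | starting material
5 | (2S)-2-hydroxy-N-methoxy-N,5-dimethylhex-4-enamide | CON(C)C(=O)[C@@H](O)CC=C(C)C | intermediate
6 | vinylmagnesium bromide | C=C[Mg]Br | starting material
7 | (4S)-4-hydroxy-7-methylocta-1,6-dien-3-one | C=CC(=O)[C@@H](O)CC=C(C)C | intermediate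
8 | isoprene | CC(=C)C=C | starting material
9 | (2S)-2-hydroxy-5-methyl-1-[(1S)-4-methylcyclohex-3-en-1-yl]hex-4-en-1-one | CC1=CC[C@H](CC1)C(=O)[C@@H](O)CC=C(C)C | intermediate
10 | acetic acid | CC(=O)O | starting material
11 | (2R)-5-methyl-1-[(1S)-4-methylcyclohex-3-en-1-yl]-1-oxohex-4-en-2-yl acetate | CC1=CC[C@H](CC1)C(=O)[C@H](OC(C)=O)CC=C(C)C | intermediate
12 | methyltitanium triisopropoxide (made in situ from MeLi and ClTi(OiPr)3) | C[Ti](OC(C)C)(OC(C)C)OC(C)C | starting material (reagent)
13 | (2R,3R)-2-hydroxy-6-methyl-2-[(1S)-4-methylcyclohex-3-en-1-yl]hept-5-en-3-yl acetate | CC1=CC[C@H](CC1)[C@@](C)(O)[C@H](OC(C)=O)CC=C(C)C | intermediate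
14 | 2,4,4,6-tetrabromocyclohexa-2,5-dienone (TBCO) | O=C1C(Br)=CC(Br)(Br)C=C1Br | starting material (reagent)
15 | (2R,3R,5R)-5-bromo-2,6,6-trimethyl-2-[(1S)-4-methylcyclohex-3-en-1-yl]oxan-3-yl acetate | CC(=O)O[C@@H]1C[C@@H](Br)C(C)(C)O[C@]1(C)[C@H]1CCC(C)=CC1 | intermediate
16 | tetrabutylammonium dichlorobromate (Bu4N+ BrCl2−, drawn as Bu4N+ Cl−·BrCl) | CCCC[N+](CCCC)(CCCC)CCCC.[Cl-].ClBr | starting material (reagent)
17 | 8-acetylcaespitol | CC(=O)O[C@@H]1C[C@@H](Br)C(C)(C)O[C@]1(C)[C@H]1CC[C@](C)(Cl)[C@@H](Br)C1 | target

## Step count

Total steps: 8. Longest linear sequence: 8.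

## Three steps most likely to fail

1. **Step 8 (bromochlorination).** The substrate's own bias (trans-diaxial opening with the THP group equatorial) works against the target, so the desired isomer will be the minor one. The major adduct can be returned to 13 with Zn/AcOH, which reverses both the vicinal dihalide and the β-bromo ether. Fallback: replace the alkene addition by an epoxide/1,2-bromine-shift sequence. Epoxidise 15 (DMDO), take the epoxide anti to the THP substituent, and open it with HBr at the tertiary carbon to give the trans-diaxial bromohydrin with Br on the THP face. Then activate the secondary OH (Tf2O, Bu4NCl) so that Br migrates through the required bromonium and chloride enters C4′ from the opposite face. This removes the diaxial product of the wrong bromonium, though partition between the target and its halogen-transposed isomer remains uncertain.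

2. **Step 6 (Felkin methyl addition to the hindered α-acetoxy ketone).** It may be slow or poorly selective, or the acetate may migrate. Fallback: build the tertiary carbinol from an alkene instead of by carbonyl addition. Takai–Lombardo methylenation of 11, acetate methanolysis, VO(acac)2/TBHP hydroxyl-directed epoxidation of the 1,1-disubstituted allylic alcohol (erythro-selective through A1,2 strain, which gives the same 2R,3R relationship), LiAlH4 opening at the CH2 terminus, then selective acetylation of the secondary OH.

3. **Step 7 (bromoetherification).** Competing 5-exo THF formation, the C5 epimer and attack at the ring alkene could all erode yield. Fallback: Hg(OCOCF3)2-mediated 6-endo oxymercuration cyclisation of 13, followed by brominative demercuration (LiBr/Br2) of the organomercurial.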